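**Retrosynthetic overview**
1. Selaginellin 29 ⇐ triaryl carbinol 28 (acid removes five MOM groups and water is lost through a para-hydroxyl to give the quinone methide) ⇐ diaryl ketone 24 + aryllithium 27.
2. The C6 alkyne of 24 ⇐ elimination of enol triflate 23, made from the C6 CH2C(=O)Ar chain; the C2 aryl group ⇐ Suzuki coupling at the C2–Cl bond of 18.
3. Feature: in ring A (central benzene; C1 methide carbon, C2 4-hydroxyphenyl, C3/C4 H, C5 CH2OH, C6 arylethynyl) the chains on the neighbouring carbons C1 and C6 end in the same 4-oxyphenyl group (C1–C(Ar) and C6–C–C(Ar)). Both therefore come from one symmetric ArCO–CH2–COAr unit inserted across a C1–C6 aryne (18 ⇐ 9 + 14).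
4. Aryne precursor 9 ⇐ 2-bromo-3-chlorophenol 1 (ortho-formylation, reduction, retro-Brook silylation/triflation, MOM ether); diketone 14 ⇐ Claisen condensation of 11 with 13.
5. Rings: none is built. All five six-membered rings are bought as benzene rings; the only ring closed is the transient four-membered ring of step 8, which opens again.

Key step: step 8

Remark: 4-hydroxyphenylboronic acid is used as its commercial pinacol ester 19 so that the phenol can be protected cleanly before coupling. Ring A numbering (C1–C6 as in line 3) is used throughout.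

**Step 1**
Reactants: 1 2-bromo-3-chlorophenol
Product: 2 3-bromo-4-chloro-2-hydroxybenzaldehyde
Conditions: MgCl2, Et3N, (CH2O)n, MeCN, reflux
Reagents that add atoms: paraformaldehyde (source of formaldehyde), C=O
Why: Magnesium-phenoxide-directed ortho-formylation (Casnati–Skattebøl reaction) can only take the one free ortho position (C5), the other being blocked by bromine; a second formaldehyde accepts hydride from the intermediate salicyl alkoxide.

**Step 2**
Reactants: 2 3-bromo-4-chloro-2-hydroxybenzaldehyde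
Product: 3 2-bromo-3-chloro-6-(hydroxymethyl)phenol
Conditions: NaBH4, MeOH/THF, 0 °C
Reagents that add atoms: none
Why: Borohydride reduction of the aldehyde should leave the aryl halides and the phenol untouched.

**Step 3**
Reactants: 3 2-bromo-3-chloro-6-(hydroxymethyl)phenol
Product: 8 3-chloro-6-(hydroxymethyl)-2-(trimethylsilyl)phenyl trifluoromethanesulfonate, via bis(trimethylsilyl) ether 4 (not isolated), via aryllithium 5 (not isolated), via lithium phenoxide 6 (not isolated), via silyl ether triflate 7 (not isolated)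
Conditions: (Me3Si)2NH, THF, reflux, then evaporate; n-BuLi, THF, −100 to −80 °C; Tf2O, −100 °C; 1 M HCl, THF, 0 °C
Reagents that add atoms: hexamethyldisilazane, C[Si](C)(C)N[Si](C)(C)C; trifluoromethanesulfonic anhydride, O=S(=O)(OS(=O)(=O)C(F)(F)F)C(F)(F)F
Why: This is the standard one-flask route from 2-bromophenols to 2-silylaryl triflates: O-silylation, bromine–lithium exchange, 1,3 O-to-C silyl shift (retro-Brook rearrangement) and O-triflation of the phenoxide, followed by mild hydrolysis of the primary silyl ether; the very low temperature should keep the aryllithium from losing LiCl.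

**Step 4**
Reactants: 8 3-chloro-6-(hydroxymethyl)-2-(trimethylsilyl)phenyl trifluoromethanesulfonate
Product: 9 3-chloro-6-[(methoxymethoxy)methyl]-2-(trimethylsilyl)phenyl trifluoromethanesulfonate
Conditions: MeOCH2Cl, i-Pr2NEt, CH2Cl2, 0 °C to rt
Reagents that add atoms: chloromethyl methyl ether, COCCl
Why: O-alkylation of the primary alcohol with the reactive alpha-chloro ether under amine base involves neither fluoride nor strong base, so the silyl/triflate pair should survive; the MOM ether is stable to fluoride, base and organolithium reagents in the later steps.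

**Step 5**
Reactants: 10 4-hydroxyacetophenone
Product: 11 1-[4-(methoxymethoxy)phenyl]ethan-1-one
Conditions: MeOCH2Cl, i-Pr2NEt, CH2Cl2, 0 °C to rt
Reagents that add atoms: chloromethyl methyl ether, COCCl
Why: Routine MOM protection of a phenol.

**Step 6**
Reactants: 12 methyl 4-hydroxybenzoate
Product: 13 methyl 4-(methoxymethoxy)benzoate
Conditions: MeOCH2Cl, i-Pr2NEt, CH2Cl2, 0 °C to rt
Reagents that add atoms: chloromethyl methyl ether, COCCl
Why: Routine MOM protection of a phenol.

**Step 7**
Reactants: 11 1-[4-(methoxymethoxy)phenyl]ethan-1-one; 13 methyl 4-(methoxymethoxy)benzoate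
Product: 14 1,3-bis[4-(methoxymethoxy)phenyl]propane-1,3-dione
Conditions: NaH, THF, reflux (slow addition of 11); AcOH quench
Reagents that add atoms: none
Why: Crossed Claisen condensation of a methyl ketone enolate with a non-enolisable aryl ester is driven by deprotonation of the 1,3-diketone formed; the MOM ethers are stable to base.

**Step 8**
Reactants: 9 3-chloro-6-[(methoxymethoxy)methyl]-2-(trimethylsilyl)phenyl trifluoromethanesulfonate; 14 1,3-bis[4-(methoxymethoxy)phenyl]propane-1,3-dione
Product: 18 2-{3-chloro-2-[4-(methoxymethoxy)benzoyl]-6-[(methoxymethoxy)methyl]phenyl}-1-[4-(methoxymethoxy)phenyl]ethan-1-one, via aryne 15 (not isolated), via aryl anion 16 (not isolated), via benzocyclobutenoxide 17 (not isolated)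
Conditions: CsF (3 equiv), MeCN, 80 °C (9 in slight excess)
Reagents that add atoms: none
Why: Fluoride attacks silicon in 9 and triflate leaves to give aryne 15, and the cesium enolate of 14 (formed by the same base) adds through carbon to C6, the aryne carbon remote from chlorine, so that the negative charge appears at C1 next to the electron-withdrawing chlorine (anion 16). The C1 anion then closes 4-exo-trig onto the neighbouring aroyl carbonyl to give benzocyclobutenoxide 17, and retro-aldol-type opening of this strained ring breaks the former CH–CO bond; this leaves the aroyl group on C1 and, after protonation, the 2-aryl-2-oxoethyl chain on C6, with no ring and no stereocentre retained. The closest known reaction type is the fluoride-induced acyl-alkylation of arynes from 2-silylaryl triflates with beta-ketoesters and 1,3-diketones, a formal insertion into the C–C sigma bond. The step needs attack at C6 and not at C1, and the inductive distortion of the aryne by the C2 chlorine should secure this against the modest steric demand of the CH2OMOM group on C5. Because 14 is symmetric, either aroyl group can migrate with the same outcome, and the product holds one non-enolisable diaryl ketone beside a single enolisable ketone, which keeps the later steps selective.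

**Step 9**
Reactants: 19 4-(4,4,5,5-tetramethyl-1,3,2-dioxaborolan-2-yl)phenol
Product: 20 2-[4-(methoxymethoxy)phenyl]-4,4,5,5-tetramethyl-1,3,2-dioxaborolane
Conditions: MeOCH2Cl, i-Pr2NEt, CH2Cl2, 0 °C to rt
Reagents that add atoms: chloromethyl methyl ether, COCCl
Why: Routine MOM protection of a phenol; the pinacol boronate tolerates the mild amine base.

**Step 10**
Reactants: 18 2-{3-chloro-2-[4-(methoxymethoxy)benzoyl]-6-[(methoxymethoxy)methyl]phenyl}-1-[4-(methoxymethoxy)phenyl]ethan-1-one; 20 2-[4-(methoxymethoxy)phenyl]-4,4,5,5-tetramethyl-1,3,2-dioxaborolane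
Product: 21 2-{4'-(methoxymethoxy)-2-[4-(methoxymethoxy)benzoyl]-4-[(methoxymethoxy)methyl]-[1,1'-biphenyl]-3-yl}-1-[4-(methoxymethoxy)phenyl]ethan-1-one
Conditions: Pd(OAc)2 (3 mol%), SPhos (6 mol%), K3PO4, toluene/H2O, 90 °C
Reagents that add atoms: none
Why: Suzuki–Miyaura coupling; zerovalent palladium carrying the electron-rich biaryl phosphine should insert into the C2–Cl bond, which is activated by the ortho ketone, and transmetalation with the boronate should outrun any enolate chemistry of the benzyl ketone.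

**Step 11**
Reactants: 21 2-{4'-(methoxymethoxy)-2-[4-(methoxymethoxy)benzoyl]-4-[(methoxymethoxy)methyl]-[1,1'-biphenyl]-3-yl}-1-[4-(methoxymethoxy)phenyl]ethan-1-one
Product: 23 (Z)-2-{4'-(methoxymethoxy)-2-[4-(methoxymethoxy)benzoyl]-4-[(methoxymethoxy)methyl]-[1,1'-biphenyl]-3-yl}-1-[4-(methoxymethoxy)phenyl]ethenyl trifluoromethanesulfonate, via potassium enolate 22 (not isolated)
Conditions: KN(SiMe3)2 (1.1 equiv), THF, −78 °C; PhNTf2, −78 to 0 °C; aq. NH4Cl
Reagents that add atoms: N-phenylbis(trifluoromethanesulfonimide), O=S(=O)(N(c1ccccc1)S(=O)(=O)C(F)(F)F)C(F)(F)F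
Why: Deprotonation at the only enolisable position (the C6 CH2) should give the Z-enolate, in which the bulky ring A lies trans to the aryl group and cis to oxygen, and O-triflation fixes this geometry with the vinylic hydrogen anti to the triflate; the diaryl ketone on C1 cannot enolise.

**Step 12**
Reactants: 23 (Z)-2-{4'-(methoxymethoxy)-2-[4-(methoxymethoxy)benzoyl]-4-[(methoxymethoxy)methyl]-[1,1'-biphenyl]-3-yl}-1-[4-(methoxymethoxy)phenyl]ethenyl trifluoromethanesulfonate
Product: 24 {4'-(methoxymethoxy)-4-[(methoxymethoxy)methyl]-3-{[4-(methoxymethoxy)phenyl]ethynyl}-[1,1'-biphenyl]-2-yl}[4-(methoxymethoxy)phenyl]methanone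
Conditions: KN(SiMe3)2 (2.2 equiv), THF, −78 to 0 °C
Reagents that add atoms: none
Why: Anti-periplanar E2 elimination of triflate and the aryl-activated vinylic hydrogen by a strong, non-nucleophilic amide base that has no beta-hydrogen and so cannot reduce the diaryl ketone.

**Step 13**
Reactants: 25 4-bromophenol
Product: 26 1-bromo-4-(methoxymethoxy)benzene
Conditions: MeOCH2Cl, i-Pr2NEt, CH2Cl2, 0 °C to rt
Reagents that add atoms: chloromethyl methyl ether, COCCl
Why: Routine MOM protection of a phenol.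

**Step 14**
Reactants: 26 1-bromo-4-(methoxymethoxy)benzene; 24 {4'-(methoxymethoxy)-4-[(methoxymethoxy)methyl]-3-{[4-(methoxymethoxy)phenyl]ethynyl}-[1,1'-biphenyl]-2-yl}[4-(methoxymethoxy)phenyl]methanone
Product: 28 {4'-(methoxymethoxy)-4-[(methoxymethoxy)methyl]-3-{[4-(methoxymethoxy)phenyl]ethynyl}-[1,1'-biphenyl]-2-yl}bis[4-(methoxymethoxy)phenyl]methanol, via aryllithium 27 (not isolated)
Conditions: 26 (3 equiv), n-BuLi, THF, −78 °C; then 24, −78 to 0 °C; aq. NH4Cl
Reagents that add atoms: none
Why: Bromine–lithium exchange followed by 1,2-addition of the aryllithium to the non-enolisable diaryl ketone; the alkyne and the MOM ethers are inert, and the slim alkynyl group on C6 leaves one face of the hindered carbonyl accessible.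

**Step 15**
Reactants: 28 {4'-(methoxymethoxy)-4-[(methoxymethoxy)methyl]-3-{[4-(methoxymethoxy)phenyl]ethynyl}-[1,1'-biphenyl]-2-yl}bis[4-(methoxymethoxy)phenyl]methanol
Product: 29 selaginellin
Conditions: 3 M HCl (aq.), MeOH/THF, 50 °C; buffered aqueous work-up
Reagents that add atoms: none
Why: Acid-catalysed acetal cleavage should remove all five MOM groups (methanol takes up the formaldehyde as dimethoxymethane), and the doubly para-hydroxy-stabilised tertiary carbinol loses water through one hydroxyphenyl ring to give the quinone methide; any methanol adduct at the methide carbon should revert on aqueous work-up.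

**Compound list**
1 | 2-bromo-3-chlorophenol | Oc1cccc(Cl)c1Br | starting material
2 | 3-bromo-4-chloro-2-hydroxybenzaldehyde | O=Cc1ccc(Cl)c(Br)c1O | intermediate
3 | 2-bromo-3-chloro-6-(hydroxymethyl)phenol | OCc1ccc(Cl)c(Br)c1O | intermediate
4 | (2-bromo-3-chloro-6-{[(trimethylsilyl)oxy]methyl}phenoxy)trimethylsilane (not isolated) | C[Si](C)(C)OCc1ccc(Cl)c(Br)c1O[Si](C)(C)C | intermediate
5 | {2-chloro-6-[(trimethylsilyl)oxy]-5-{[(trimethylsilyl)oxy]methyl}phenyl}lithium (not isolated) | C[Si](C)(C)OCc1ccc(Cl)c([Li])c1O[Si](C)(C)C | intermediate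
6 | lithium 3-chloro-2-(trimethylsilyl)-6-{[(trimethylsilyl)oxy]methyl}phenoxide (not isolated) | C[Si](C)(C)OCc1ccc(Cl)c([Si](C)(C)C)c1[O-].[Li+] | intermediate
7 | 3-chloro-2-(trimethylsilyl)-6-{[(trimethylsilyl)oxy]methyl}phenyl trifluoromethanesulfonate (not isolated) | C[Si](C)(C)OCc1ccc(Cl)c([Si](C)(C)C)c1OS(=O)(=O)C(F)(F)F | intermediate
8 | 3-chloro-6-(hydroxymethyl)-2-(trimethylsilyl)phenyl trifluoromethanesulfonate | OCc1ccc(Cl)c([Si](C)(C)C)c1OS(=O)(=O)C(F)(F)F | intermediate
9 | 3-chloro-6-[(methoxymethoxy)methyl]-2-(trimethylsilyl)phenyl trifluoromethanesulfonate (aryne precursor) | COCOCc1ccc(Cl)c([Si](C)(C)C)c1OS(=O)(=O)C(F)(F)F | intermediate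
10 | 4-hydroxyacetophenone | CC(=O)c1ccc(O)cc1 | starting material
11 | 1-[4-(methoxymethoxy)phenyl]ethan-1-one | CC(=O)c1ccc(OCOC)cc1 | intermediate
12 | methyl 4-hydroxybenzoate | COC(=O)c1ccc(O)cc1 | starting material
13 | methyl 4-(methoxymethoxy)benzoate | COCOc1ccc(C(=O)OC)cc1 | intermediate
14 | 1,3-bis[4-(methoxymethoxy)phenyl]propane-1,3-dione | COCOc1ccc(C(=O)CC(=O)c2ccc(OCOC)cc2)cc1 | intermediate
15 | 3-chloro-6-[(methoxymethoxy)methyl]benzyne, triple bond between C1 and C6 of ring A (not isolated) | COCOCC1=CC=C(Cl)C#C1 | intermediate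
16 | cesium 2-{1,3-bis[4-(methoxymethoxy)phenyl]-1,3-dioxopropan-2-yl}-6-chloro-3-[(methoxymethoxy)methyl]benzen-1-ide, carbanion at C1 (not isolated) | COCOCc1ccc(Cl)[c-]c1C(C(=O)c1ccc(OCOC)cc1)C(=O)c1ccc(OCOC)cc1.[Cs+] | intermediate
17 | cesium 5-chloro-2-[(methoxymethoxy)methyl]-8-[4-(methoxymethoxy)benzoyl]-7-[4-(methoxymethoxy)phenyl]bicyclo[4.2.0]octa-1,3,5-trien-7-olate, racemic, either diastereomer (not isolated) | COCOCc1ccc(Cl)c2c1C(C(=O)c1ccc(OCOC)cc1)C2([O-])c1ccc(OCOC)cc1.[Cs+] | intermediate
18 | 2-{3-chloro-2-[4-(methoxymethoxy)benzoyl]-6-[(methoxymethoxy)methyl]phenyl}-1-[4-(methoxymethoxy)phenyl]ethan-1-one | COCOCc1ccc(Cl)c(C(=O)c2ccc(OCOC)cc2)c1CC(=O)c1ccc(OCOC)cc1 | intermediate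
19 | 4-(4,4,5,5-tetramethyl-1,3,2-dioxaborolan-2-yl)phenol | Oc1ccc(B2OC(C)(C)C(C)(C)O2)cc1 | starting material
20 | 2-[4-(methoxymethoxy)phenyl]-4,4,5,5-tetramethyl-1,3,2-dioxaborolane | COCOc1ccc(B2OC(C)(C)C(C)(C)O2)cc1 | intermediate
21 | 2-{4'-(methoxymethoxy)-2-[4-(methoxymethoxy)benzoyl]-4-[(methoxymethoxy)methyl]-[1,1'-biphenyl]-3-yl}-1-[4-(methoxymethoxy)phenyl]ethan-1-one | COCOCc1ccc(-c2ccc(OCOC)cc2)c(C(=O)c2ccc(OCOC)cc2)c1CC(=O)c1ccc(OCOC)cc1 | intermediate
22 | potassium (Z)-2-{4'-(methoxymethoxy)-2-[4-(methoxymethoxy)benzoyl]-4-[(methoxymethoxy)methyl]-[1,1'-biphenyl]-3-yl}-1-[4-(methoxymethoxy)phenyl]ethen-1-olate (not isolated) | COCOCc1ccc(-c2ccc(OCOC)cc2)c(C(=O)c2ccc(OCOC)cc2)c1/C=C(\[O-])c1ccc(OCOC)cc1.[K+] | intermediate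
23 | (Z)-2-{4'-(methoxymethoxy)-2-[4-(methoxymethoxy)benzoyl]-4-[(methoxymethoxy)methyl]-[1,1'-biphenyl]-3-yl}-1-[4-(methoxymethoxy)phenyl]ethenyl trifluoromethanesulfonate | COCOCc1ccc(-c2ccc(OCOC)cc2)c(C(=O)c2ccc(OCOC)cc2)c1/C=C(\OS(=O)(=O)C(F)(F)F)c1ccc(OCOC)cc1 | intermediate
24 | {4'-(methoxymethoxy)-4-[(methoxymethoxy)methyl]-3-{[4-(methoxymethoxy)phenyl]ethynyl}-[1,1'-biphenyl]-2-yl}[4-(methoxymethoxy)phenyl]methanone | COCOCc1ccc(-c2ccc(OCOC)cc2)c(C(=O)c2ccc(OCOC)cc2)c1C#Cc1ccc(OCOC)cc1 | intermediate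
25 | 4-bromophenol | Oc1ccc(Br)cc1 | starting material
26 | 1-bromo-4-(methoxymethoxy)benzene | COCOc1ccc(Br)cc1 | intermediate
27 | [4-(methoxymethoxy)phenyl]lithium (not isolated) | [Li]c1ccc(OCOC)cc1 | intermediate
28 | {4'-(methoxymethoxy)-4-[(methoxymethoxy)methyl]-3-{[4-(methoxymethoxy)phenyl]ethynyl}-[1,1'-biphenyl]-2-yl}bis[4-(methoxymethoxy)phenyl]methanol | COCOCc1ccc(-c2ccc(OCOC)cc2)c(C(O)(c2ccc(OCOC)cc2)c2ccc(OCOC)cc2)c1C#Cc1ccc(OCOC)cc1 | intermediate
29 | selaginellin, 4-{[4'-hydroxy-4-(hydroxymethyl)-3-[(4-hydroxyphenyl)ethynyl]-[1,1'-biphenyl]-2-yl](4-hydroxyphenyl)methylidene}cyclohexa-2,5-dien-1-one | O=C1C=CC(=C(c2ccc(O)cc2)c2c(-c3ccc(O)cc3)ccc(CO)c2C#Cc2ccc(O)cc2)C=C1 | target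

**Step count**
Total: 15 steps. Longest linear sequence: 10 steps (1, 2, 3, 4, 8, 10, 11, 12, 14, 15) from 2-bromo-3-chlorophenol.

**Steps most likely to fail**

Step 8 (key step). After the C6–C bond has formed, the aryl anion at C1 may take up the acidic methine proton of the adduct, or lose chloride, before it closes on the carbonyl group. The hindered diaryl enolate may also add too slowly to compete with decay of the aryne. The result would be plain C-arylation or decomposition in place of insertion. The fallback inserts the same aryne into a beta-ketoester, the substrate class on which this insertion is best established, and adds the second aryl ketone afterwards by acylation. It sets out from 9, 11 and 13. Ketone 11 is carbomethoxylated (dimethyl carbonate, NaH, THF, reflux) to methyl 3-[4-(methoxymethoxy)phenyl]-3-oxopropanoate F1. F1 and 9 with CsF in MeCN at 80 °C should give methyl 2-{3-chloro-2-[4-(methoxymethoxy)benzoyl]-6-[(methoxymethoxy)methyl]phenyl}acetate F2, since the ketone carbonyl, more electrophilic than the ester, is the one that migrates to C1. Crossed Claisen acylation of the enolate of F2 with ester 13 (NaH, THF, reflux) gives racemic methyl 2-{3-chloro-2-[4-(methoxymethoxy)benzoyl]-6-[(methoxymethoxy)methyl]phenyl}-3-[4-(methoxymethoxy)phenyl]-3-oxopropanoate F3. Krapcho dealkoxycarbonylation (LiCl, wet DMSO, 130 °C) then comes back to the route at 18.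

Step 3. The aryllithium flanked by chlorine may lose LiCl to an aryne before the silyl group has moved from oxygen to carbon, and silicon may exchange between the phenolic and the benzylic oxygen before triflation, which would give mixtures. The fallback avoids both an aryllithium next to chlorine and silicon on the benzylic oxygen. It sets out from 3. The two hydroxyl groups are tied up as the acetonide (2,2-dimethoxypropane, pyridinium p-toluenesulfonate, acetone, rt) to give 8-bromo-7-chloro-2,2-dimethyl-4H-1,3-benzodioxine F4. Bromine–magnesium exchange (i-PrMgCl·LiCl, THF, −15 °C) gives the thermally stable (7-chloro-2,2-dimethyl-4H-1,3-benzodioxin-8-yl)magnesium chloride F5, which is silylated on carbon (Me3SiCl, −15 to 40 °C) to (7-chloro-2,2-dimethyl-4H-1,3-benzodioxin-8-yl)trimethylsilane F6. Mild hydrolysis of the acetonide (AcOH/H2O/THF, rt) gives 3-chloro-6-(hydroxymethyl)-2-(trimethylsilyl)phenol F7. Phenol-selective triflation (PhNTf2, K2CO3, MeCN, rt), in which the aliphatic alcohol does not react, comes back to the route at 8.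

Step 12. The amide base may attack the sulfur of the triflate and return the enolate, or the elimination may stall because the vinylic hydrogen is shielded by the two ortho substituents of ring A, or because some enol triflate has the hydrogen syn to the leaving group. The fallback builds the alkyne by cleavage, homologation and cross-coupling instead of elimination. It sets out from 21 and uses 26. Enolate 22 is silylated on oxygen (KN(SiMe3)2, t-BuMe2SiCl, THF, −78 to 0 °C) to tert-butyl{[(Z)-2-{4'-(methoxymethoxy)-2-[4-(methoxymethoxy)benzoyl]-4-[(methoxymethoxy)methyl]-[1,1'-biphenyl]-3-yl}-1-[4-(methoxymethoxy)phenyl]ethenyl]oxy}dimethylsilane F8. Ozonolysis of this electron-rich double bond (O3, CH2Cl2, −78 °C; Me2S) gives 4'-(methoxymethoxy)-2-[4-(methoxymethoxy)benzoyl]-4-[(methoxymethoxy)methyl]-[1,1'-biphenyl]-3-carbaldehyde F9. Ohira–Bestmann homologation (dimethyl (1-diazo-2-oxopropyl)phosphonate, K2CO3, MeOH, rt) gives {3-ethynyl-4'-(methoxymethoxy)-4-[(methoxymethoxy)methyl]-[1,1'-biphenyl]-2-yl}[4-(methoxymethoxy)phenyl]methanone F10. Copper-free Sonogashira coupling with bromide 26 (PdCl2(MeCN)2, XPhos, Cs2CO3, MeCN, 80 °C) comes back to the route at 24.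

**Further compounds**
F1 | step 8 | methyl 3-[4-(methoxymethoxy)phenyl]-3-oxopropanoate | COCOc1ccc(C(=O)CC(=O)OC)cc1
F2 | step 8 | methyl 2-{3-chloro-2-[4-(methoxymethoxy)benzoyl]-6-[(methoxymethoxy)methyl]phenyl}acetate | COCOCc1ccc(Cl)c(C(=O)c2ccc(OCOC)cc2)c1CC(=O)OC
F3 | step 8 | methyl 2-{3-chloro-2-[4-(methoxymethoxy)benzoyl]-6-[(methoxymethoxy)methyl]phenyl}-3-[4-(methoxymethoxy)phenyl]-3-oxopropanoate (racemic) | COCOCc1ccc(Cl)c(C(=O)c2ccc(OCOC)cc2)c1C(C(=O)OC)C(=O)c1ccc(OCOC)cc1
F4 | step 3 | 8-bromo-7-chloro-2,2-dimethyl-4H-1,3-benzodioxine | CC1(C)OCc2ccc(Cl)c(Br)c2O1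
F5 | step 3 | (7-chloro-2,2-dimethyl-4H-1,3-benzodioxin-8-yl)magnesium chloride | CC1(C)OCc2ccc(Cl)c([Mg]Cl)c2O1
F6 | step 3 | (7-chloro-2,2-dimethyl-4H-1,3-benzodioxin-8-yl)trimethylsilane | CC1(C)OCc2ccc(Cl)c([Si](C)(C)C)c2O1
F7 | step 3 | 3-chloro-6-(hydroxymethyl)-2-(trimethylsilyl)phenol | OCc1ccc(Cl)c([Si](C)(C)C)c1O
F8 | step 12 | tert-butyl{[(Z)-2-{4'-(methoxymethoxy)-2-[4-(methoxymethoxy)benzoyl]-4-[(methoxymethoxy)methyl]-[1,1'-biphenyl]-3-yl}-1-[4-(methoxymethoxy)phenyl]ethenyl]oxy}dimethylsilane | COCOCc1ccc(-c2ccc(OCOC)cc2)c(C(=O)c2ccc(OCOC)cc2)c1/C=C(\O[Si](C)(C)C(C)(C)C)c1ccc(OCOC)cc1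
F9 | step 12 | 4'-(methoxymethoxy)-2-[4-(methoxymethoxy)benzoyl]-4-[(methoxymethoxy)methyl]-[1,1'-biphenyl]-3-carbaldehyde | COCOCc1ccc(-c2ccc(OCOC)cc2)c(C(=O)c2ccc(OCOC)cc2)c1C=O
F10 | step 12 | {3-ethynyl-4'-(methoxymethoxy)-4-[(methoxymethoxy)methyl]-[1,1'-biphenyl]-2-yl}[4-(methoxymethoxy)phenyl]methanone | COCOCc1ccc(-c2ccc(OCOC)cc2)c(C(=O)c2ccc(OCOC)cc2)c1C#C
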